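**Plan**
- Retrosynthesis: the O1–C2 bond of ring C is cut first (back to a trans chalcone epoxide with a silylated ring A phenol), then the epoxide oxygen and the Cα=Cβ bond (aldol cut to a ring B aldehyde and a ring A acetophenone), then the cyclohexene bonds C1–C6 and C4–C5 ([4+2] cut to a 2'-hydroxychalcone and a 1-aryl-3-methylbutadiene), and last the aryl–vinyl bond of the diene.
- Forward: diene by Suzuki–Miyaura coupling and chalcone by Claisen–Schmidt condensation; the methylcyclohexene arises first by an exo Diels–Alder reaction; a second Claisen–Schmidt condensation extends ring B; epoxidation; ring C closes last; global deprotection.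
- Enabling feature: ring C (O1, C2, C3, C4) carries trans substituents at C2 and C3, and its O1–C2 bond is benzylic to ring B, whose oxygens sit ortho and para to C2; a trans chalcone epoxide therefore already holds both stereocentres and is opened at C2 by the ring A phenoxide.
- Stereochemistry: C1, C5 and C6 of the cyclohexene come from the boron/VANOL-promoted exo cycloaddition (the E-enone gives the 5,6-trans pair); C2 and C3 come from the poly-L-leucine epoxidation and are carried into ring C by inversion at C2 and retention at C3.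

Key step: step 12

Remark: (S)-VANOL is taken to expose the face of the boron-bound enone that leads to the (1R,5S,6R) adduct; if the sense of induction is the opposite, (R)-VANOL is used and nothing else changes.

**Route**

Step 1
Reactants: 1 2,4-dihydroxybenzaldehyde
Product: 2 2,4-bis(methoxymethoxy)benzaldehyde
Conditions: NaH, MOMCl, DMF, 0 °C to rt
Reagents that add atoms: chloromethyl methyl ether (MOMCl), COCCl
Why: Williamson-type O-alkylation of both sodium phenoxides, the strong base being needed for the hydrogen-bonded 2-OH; no stereocentre is formed.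

Step 2
Reactants: 3 2,4-dihydroxyacetophenone
Product: 4 1-[2-hydroxy-4-(methoxymethoxy)phenyl]ethan-1-one
Conditions: MOMCl, K2CO3, acetone, rt
Reagents that add atoms: chloromethyl methyl ether (MOMCl), COCCl
Why: Williamson-type O-alkylation under weak base touches only the 4-OH, because the 2-OH is held in a hydrogen bond to the ketone; no stereocentre is formed.

Step 3
Reactants: 2 2,4-bis(methoxymethoxy)benzaldehyde; 4 1-[2-hydroxy-4-(methoxymethoxy)phenyl]ethan-1-one
Product: 6 (E)-3-[2,4-bis(methoxymethoxy)phenyl]-1-[2-hydroxy-4-(methoxymethoxy)phenyl]prop-2-en-1-one (dienophile chalcone), via aldol adduct 5 (not isolated)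
Conditions: KOH, EtOH–H2O, rt
Reagents that add atoms: none
Why: Claisen–Schmidt condensation in which the enolate of 4 adds to the non-enolisable aldehyde 2 and E1cB loss of water from 5 gives the thermodynamically favoured E-enone, the methoxymethyl ethers being inert to hydroxide.

Step 4
Reactants: 2 2,4-bis(methoxymethoxy)benzaldehyde
Product: 10 3-iodo-2,4-bis(methoxymethoxy)benzaldehyde, via lithium α-amino alkoxide 7 (not isolated), via C-3 aryllithium 8 (not isolated), via iodinated α-amino alkoxide 9 (not isolated)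
Conditions: 1-methylpiperazine, n-BuLi, THF, −20 °C; then 2; then n-BuLi, −20 to 0 °C; then I2, −78 °C to rt; H2O
Reagents that add atoms: iodine, II
Why: Directed ortho-metalation with in situ protection of the aldehyde, in which lithium 4-methylpiperazin-1-ide adds to the formyl group to give a weakly directing α-amino alkoxide, n-BuLi removes the C-3 proton flanked by both methoxymethoxy groups (the most acidic, doubly coordinated site), iodine traps the aryllithium and water releases the aldehyde, so that no stereocentre remains.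

Step 5
Reactants: 11 2-methylbut-1-en-3-yne
Product: 12 2-[(1E)-3-methylbuta-1,3-dien-1-yl]-4,4,5,5-tetramethyl-1,3,2-dioxaborolane
Conditions: pinacolborane, Cp2Zr(H)Cl (cat.), Et3N (cat.), neat, 60 °C
Reagents that add atoms: pinacolborane, CC1(C)OBOC1(C)C
Why: Cp2Zr(H)Cl-catalysed hydroboration of the terminal alkyne is a syn, anti-Markovnikov addition (hydrozirconation, then transfer to boron), so the E-alkenylboronate forms and the 1,1-disubstituted alkene is left alone.

Step 6
Reactants: 10 3-iodo-2,4-bis(methoxymethoxy)benzaldehyde; 12 dienylboronate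
Product: 13 2,4-bis(methoxymethoxy)-3-[(1E)-3-methylbuta-1,3-dien-1-yl]benzaldehyde (diene)
Conditions: Pd(OAc)2 (cat.), SPhos (cat.), K3PO4, THF–H2O, 50 °C
Reagents that add atoms: none
Why: Suzuki–Miyaura coupling (oxidative addition of zerovalent palladium into the C–I bond, transmetalation, reductive elimination) joins the two sp2 carbons with retention of the E geometry, the bulky biaryl phosphine coping with the doubly ortho-substituted iodide and the mild base sparing the aldehyde.

Step 7
Reactants: 6 dienophile chalcone; 13 diene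
Product: 16 3-[(1R,5S,6R)-6-[2-hydroxy-4-(methoxymethoxy)benzoyl]-5-[2,4-bis(methoxymethoxy)phenyl]-3-methylcyclohex-2-en-1-yl]-2,4-bis(methoxymethoxy)benzaldehyde (exo cycloadduct), via chalcone boron chelate 14 (not isolated), via cycloadduct boron chelate 15 (not isolated)
Conditions: (S)-VANOL, BH3·THF, AcOH, THF, rt (until H2 evolution stops); then 6 and 13, 4 Å molecular sieves, PhCF3, rt; aqueous work-up
Reagents that add atoms: none
Why: Diels–Alder reaction of a 2'-hydroxychalcone activated as a boron chelate, a known entry to cyclohexenes of this family, in which the phenol and ketone of 6 bind the VANOL–boron unit and lower the enone LUMO, the CH2 terminus of the diene bonds to the β-carbon and the aryl-bearing terminus to the α-carbon, the E-enone gives the 5,6-trans pair suprafacially, the exo transition state expected for the bulky chelate gives the 1,6-trans pair, and the (S)-ligand blocks one enone face to set the (1R,5S,6R) series.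

Step 8
Reactants: 16 exo cycloadduct
Product: 17 3-[(1R,5S,6R)-6-[2,4-bis(methoxymethoxy)benzoyl]-5-[2,4-bis(methoxymethoxy)phenyl]-3-methylcyclohex-2-en-1-yl]-2,4-bis(methoxymethoxy)benzaldehyde (core aldehyde)
Conditions: NaH, MOMCl, THF–DMF, 0 °C
Reagents that add atoms: chloromethyl methyl ether (MOMCl), COCCl
Why: Williamson-type O-alkylation of the chelated sodium phenoxide caps the last free phenol before the basic and oxidative steps, and C6 already has its thermodynamically preferred all-trans arrangement, so brief contact with base cannot scramble it.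

Step 9
Reactants: 17 core aldehyde; 4 1-[2-hydroxy-4-(methoxymethoxy)phenyl]ethan-1-one
Product: 19 (E)-enone joining ring B of the core to the 2-hydroxy-4-(methoxymethoxy)phenyl ketone of ring A (core chalcone), via aldol adduct 18 (not isolated)
Conditions: KOH, EtOH–THF–H2O, rt
Reagents that add atoms: none
Why: Claisen–Schmidt condensation of the non-enolisable ring B aldehyde with the enolate of 4, then E1cB dehydration of 18, gives the E-enone, while the hindered core ketone has a single α-hydrogen at a centre that is already in its most stable configuration.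

Step 10
Reactants: 19 core chalcone
Product: 20 triisopropylsilyl ether of the ring A phenol of 19 (silylated chalcone)
Conditions: TIPSCl, imidazole, DMAP (cat.), DMF, 40 °C
Reagents that add atoms: chlorotri(propan-2-yl)silane (TIPSCl), CC(C)[Si](Cl)(C(C)C)C(C)C
Why: Imidazole-promoted silylation masks the phenol that must act as nucleophile later and prevents flavanone formation and Dakin- or Algar–Flynn–Oyamada-type oxidation under basic peroxide, the bulky triisopropylsilyl group being expected to survive amine/peroxide conditions yet fall to fluoride.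

Step 11
Reactants: 20 silylated chalcone
Product: 21 (2R,3S)-epoxy ketone of 20 (chalcone epoxide, αR,βS)
Conditions: poly-L-leucine, urea–H2O2, DBU, THF, rt; isolation without acidic silica
Reagents that add atoms: hydrogen peroxide (used as its urea adduct), OO
Why: Juliá–Colonna epoxidation, a Weitz–Scheffer conjugate addition of hydroperoxide and ring closure within the helical poly-L-leucine, is known to give (αR,βS) epoxides of E-chalcones, so both new stereocentres (oxirane 2R,3S, trans) are set by the catalyst, and the nucleophilic oxidant ignores the electron-rich cyclohexene and the non-conjugated ketone.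

Step 12
Reactants: 21 chalcone epoxide
Product: 23 (2R,3R)-3-hydroxy-7-(methoxymethoxy)-2-aryl-2,3-dihydro-4H-chromen-4-one carrying the fully protected core (heptakis(methoxymethyl) ether of guangsangon K), via desilylated phenol epoxide 22 (not isolated)
Conditions: Bu4NF, AcOH, THF, 0 °C to rt
Reagents that add atoms: none
Why: Fluoride cleaves the aryl O–Si bond and the liberated ring A phenoxide attacks the benzylic oxirane carbon from the side opposite to its C–O bond in an SN2-like opening that forms O1–C2, after which acetic acid protonates the C3 alkoxide and keeps the medium too weakly basic to epimerise or ring-contract the product. The closest known reaction is the cyclisation of 2'-hydroxychalcone epoxides to trans-dihydroflavonols, the ring-forming stage of Algar–Flynn–Oyamada-type syntheses. Ring C closes in the 6-endo-tet mode. C2 is set by stereospecific inversion of the (3S) oxirane carbon and C3 by retention at the (2R) oxirane carbon, so the catalyst-derived trans epoxide becomes (2R,3R), and any ionisation at C2 would still collapse to the same, more stable 2,3-trans isomer. The selectivity needed is 6-endo over 5-exo attack at the carbon next to the ketone; it is secured by the ortho and para oxygens of ring B, which weaken the benzylic C–O bond and stabilise positive charge at C2, and by the absence of a substituent at C6' of ring A, which in related cases is what diverts such openings to benzofuranones.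

Step 13
Reactants: 23 heptakis(methoxymethyl) ether of guangsangon K
Product: 24 guangsangon K
Conditions: HCl in MeOH, THF, rt to 40 °C
Reagents that add atoms: none
Why: Acid-catalysed transacetalisation of the seven aryl methoxymethyl ethers to dimethoxymethane frees all phenols without touching a stereocentre, the acid being kept dilute and the temperature low because the trisubstituted alkene and the ketone flanked by ortho-phenols could otherwise cyclise or ketalise.

**Compound list**

1 | 2,4-dihydroxybenzaldehyde | O=Cc1ccc(O)cc1O | starting material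
2 | 2,4-bis(methoxymethoxy)benzaldehyde | O=Cc1ccc(OCOC)cc1OCOC | intermediate
3 | 2,4-dihydroxyacetophenone | CC(=O)c1ccc(O)cc1O | starting material
4 | 1-[2-hydroxy-4-(methoxymethoxy)phenyl]ethan-1-one | CC(=O)c1ccc(OCOC)cc1O | intermediate
5 | 3-hydroxy-3-[2,4-bis(methoxymethoxy)phenyl]-1-[2-hydroxy-4-(methoxymethoxy)phenyl]propan-1-one (aldol adduct, racemic carbinol, not isolated) | O=C(CC(O)c1ccc(OCOC)cc1OCOC)c1ccc(OCOC)cc1O | intermediate
6 | (E)-3-[2,4-bis(methoxymethoxy)phenyl]-1-[2-hydroxy-4-(methoxymethoxy)phenyl]prop-2-en-1-one | O=C(/C=C/c1ccc(OCOC)cc1OCOC)c1ccc(OCOC)cc1O | intermediate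
7 | lithium [2,4-bis(methoxymethoxy)phenyl](4-methylpiperazin-1-yl)methanolate (racemic, not isolated) | [Li+].[O-]C(N1CCN(C)CC1)c1ccc(OCOC)cc1OCOC | intermediate
8 | C-3 lithio derivative of 7 (not isolated) | [Li+].[O-]C(N1CCN(C)CC1)c1ccc(OCOC)c([Li])c1OCOC | intermediate
9 | lithium [3-iodo-2,4-bis(methoxymethoxy)phenyl](4-methylpiperazin-1-yl)methanolate (racemic, not isolated) | [Li+].[O-]C(N1CCN(C)CC1)c1ccc(OCOC)c(I)c1OCOC | intermediate
10 | 3-iodo-2,4-bis(methoxymethoxy)benzaldehyde | O=Cc1ccc(OCOC)c(I)c1OCOC | intermediate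
11 | 2-methylbut-1-en-3-yne | C=C(C)C#C | starting material
12 | 2-[(1E)-3-methylbuta-1,3-dien-1-yl]-4,4,5,5-tetramethyl-1,3,2-dioxaborolane | C=C(C)/C=C/B1OC(C)(C)C(C)(C)O1 | intermediate
13 | 2,4-bis(methoxymethoxy)-3-[(1E)-3-methylbuta-1,3-dien-1-yl]benzaldehyde | O=Cc1ccc(OCOC)c(/C=C/C(C)=C)c1OCOC | intermediate
14 | (S)-VANOL-derived spiro borate of 6, boron bound to both VANOL oxygens, the phenolate oxygen and the carbonyl oxygen (S axis, not encoded in the SMILES; not isolated) | COCOc1ccc2c(c1)O[B-]3(Oc4c(-c5c(O3)c6ccccc6cc5-c5ccccc5)c(-c5ccccc5)cc5ccccc45)[O+]=C2/C=C/c1ccc(OCOC)cc1OCOC | intermediate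
15 | (S)-VANOL-derived spiro borate of cycloadduct 16, same binding mode (S axis, not encoded in the SMILES; not isolated) | COCOc1ccc2c(c1)O[B-]3(Oc4c(-c5c(O3)c6ccccc6cc5-c5ccccc5)c(-c5ccccc5)cc5ccccc45)[O+]=C2[C@@H]1[C@@H](c2ccc(OCOC)cc2OCOC)CC(C)=C[C@H]1c1c(OCOC)ccc(C=O)c1OCOC | intermediate
16 | 3-[(1R,5S,6R)-6-[2-hydroxy-4-(methoxymethoxy)benzoyl]-5-[2,4-bis(methoxymethoxy)phenyl]-3-methylcyclohex-2-en-1-yl]-2,4-bis(methoxymethoxy)benzaldehyde | CC1=C[C@@H](c2c(OCOC)ccc(C=O)c2OCOC)[C@H](C(=O)c2ccc(OCOC)cc2O)[C@@H](c2ccc(OCOC)cc2OCOC)C1 | intermediate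
17 | 3-[(1R,5S,6R)-6-[2,4-bis(methoxymethoxy)benzoyl]-5-[2,4-bis(methoxymethoxy)phenyl]-3-methylcyclohex-2-en-1-yl]-2,4-bis(methoxymethoxy)benzaldehyde | CC1=C[C@@H](c2c(OCOC)ccc(C=O)c2OCOC)[C@H](C(=O)c2ccc(OCOC)cc2OCOC)[C@@H](c2ccc(OCOC)cc2OCOC)C1 | intermediate
18 | 3-hydroxy-1-[2-hydroxy-4-(methoxymethoxy)phenyl]propan-1-one carrying at C3 the 2,4-bis(methoxymethoxy)phenyl ring B of 17 (aldol adduct, carbinol epimers, not isolated) | CC1=C[C@@H](c2c(OCOC)ccc(C(O)CC(=O)c3ccc(OCOC)cc3O)c2OCOC)[C@H](C(=O)c2ccc(OCOC)cc2OCOC)[C@@H](c2ccc(OCOC)cc2OCOC)C1 | intermediate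
19 | (E)-3-{3-[(1R,5S,6R)-6-[2,4-bis(methoxymethoxy)benzoyl]-5-[2,4-bis(methoxymethoxy)phenyl]-3-methylcyclohex-2-en-1-yl]-2,4-bis(methoxymethoxy)phenyl}-1-[2-hydroxy-4-(methoxymethoxy)phenyl]prop-2-en-1-one | CC1=C[C@@H](c2c(OCOC)ccc(/C=C/C(=O)c3ccc(OCOC)cc3O)c2OCOC)[C@H](C(=O)c2ccc(OCOC)cc2OCOC)[C@@H](c2ccc(OCOC)cc2OCOC)C1 | intermediate
20 | (E)-3-{3-[(1R,5S,6R)-6-[2,4-bis(methoxymethoxy)benzoyl]-5-[2,4-bis(methoxymethoxy)phenyl]-3-methylcyclohex-2-en-1-yl]-2,4-bis(methoxymethoxy)phenyl}-1-[4-(methoxymethoxy)-2-{[tri(propan-2-yl)silyl]oxy}phenyl]prop-2-en-1-one | CC1=C[C@@H](c2c(OCOC)ccc(/C=C/C(=O)c3ccc(OCOC)cc3O[Si](C(C)C)(C(C)C)C(C)C)c2OCOC)[C@H](C(=O)c2ccc(OCOC)cc2OCOC)[C@@H](c2ccc(OCOC)cc2OCOC)C1 | intermediate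
21 | [(2R,3S)-3-{3-[(1R,5S,6R)-6-[2,4-bis(methoxymethoxy)benzoyl]-5-[2,4-bis(methoxymethoxy)phenyl]-3-methylcyclohex-2-en-1-yl]-2,4-bis(methoxymethoxy)phenyl}oxiran-2-yl][4-(methoxymethoxy)-2-{[tri(propan-2-yl)silyl]oxy}phenyl]methanone | CC1=C[C@@H](c2c(OCOC)ccc([C@@H]3O[C@H]3C(=O)c3ccc(OCOC)cc3O[Si](C(C)C)(C(C)C)C(C)C)c2OCOC)[C@H](C(=O)c2ccc(OCOC)cc2OCOC)[C@@H](c2ccc(OCOC)cc2OCOC)C1 | intermediate
22 | [(2R,3S)-3-{3-[(1R,5S,6R)-6-[2,4-bis(methoxymethoxy)benzoyl]-5-[2,4-bis(methoxymethoxy)phenyl]-3-methylcyclohex-2-en-1-yl]-2,4-bis(methoxymethoxy)phenyl}oxiran-2-yl][2-hydroxy-4-(methoxymethoxy)phenyl]methanone (formed as its tetrabutylammonium phenoxide, not isolated) | CC1=C[C@@H](c2c(OCOC)ccc([C@@H]3O[C@H]3C(=O)c3ccc(OCOC)cc3O)c2OCOC)[C@H](C(=O)c2ccc(OCOC)cc2OCOC)[C@@H](c2ccc(OCOC)cc2OCOC)C1 | intermediate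
23 | (2R,3R)-2-{3-[(1R,5S,6R)-6-[2,4-bis(methoxymethoxy)benzoyl]-5-[2,4-bis(methoxymethoxy)phenyl]-3-methylcyclohex-2-en-1-yl]-2,4-bis(methoxymethoxy)phenyl}-3-hydroxy-7-(methoxymethoxy)-2,3-dihydro-4H-chromen-4-one | CC1=C[C@@H](c2c(OCOC)ccc([C@H]3Oc4cc(OCOC)ccc4C(=O)[C@@H]3O)c2OCOC)[C@H](C(=O)c2ccc(OCOC)cc2OCOC)[C@@H](c2ccc(OCOC)cc2OCOC)C1 | intermediate
24 | guangsangon K, (2R,3R)-2-{3-[(1R,5S,6R)-6-(2,4-dihydroxybenzoyl)-5-(2,4-dihydroxyphenyl)-3-methylcyclohex-2-en-1-yl]-2,4-dihydroxyphenyl}-3,7-dihydroxy-2,3-dihydro-4H-chromen-4-one | CC1=C[C@@H](c2c(O)ccc([C@H]3Oc4cc(O)ccc4C(=O)[C@@H]3O)c2O)[C@H](C(=O)c2ccc(O)cc2O)[C@@H](c2ccc(O)cc2O)C1 | target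

**Step count and risks**

Total steps: 13. Longest linear sequence: 10 steps (1 → 2 → 10 → 13 → 16 → 17 → 19 → 20 → 21 → 23 → 24).

Steps most likely to fail:

1. Step 7. The cycloaddition may show poor exo/endo or facial discrimination, because the diene carries a bulky 2,6-dioxygenated aryl group and a Lewis-basic aldehyde that can compete for boron. Fallback: the stereocentres are obtained by resolution instead of asymmetric induction. Setting out from 6 and 13, cycloaddition without a chiral promoter (toluene, sealed tube, 150 °C; the hydrogen-bonded 2'-hydroxy enone is activated enough) and chromatographic enrichment of the exo diastereomer should give the racemate, that is 16 together with the enantiomer of 16 F1. Acylation of the phenol with (1S)-camphanic chloride (Et3N, DMAP, CH2Cl2) gives two diastereomeric aryl esters, the (1S)-camphanate of 16 F2 and the (1S)-camphanate of the enantiomer F3, to be separated by chromatography or crystallisation. Methanolysis of F2 (K2CO3, MeOH, 0 °C) returns 16, and the route continues with step 8.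

2. Step 11. Oxygen transfer inside the polypeptide may be slow and poorly face-selective for an enone flanked by ortho substituents on both aryl rings, and the basic peroxide may cleave the aryl silyl ether or degrade the very electron-rich epoxide. Fallback: the epoxide is built by C–C bond formation (asymmetric Darzens condensation) instead of oxygen transfer. Setting out from 4, silylation (TIPSCl, imidazole, DMF) gives 1-[4-(methoxymethoxy)-2-{[tri(propan-2-yl)silyl]oxy}phenyl]ethan-1-one F4. Chlorination of its lithium enolate (LiN(SiMe3)2, THF, −78 °C; then N-chlorosuccinimide) gives 2-chloro-1-[4-(methoxymethoxy)-2-{[tri(propan-2-yl)silyl]oxy}phenyl]ethan-1-one F5. Condensation of F5 with the core aldehyde 17 under phase-transfer conditions (cinchona-derived quaternary ammonium chloride, LiOH·H2O, CH2Cl2, 0 °C) forms the trans epoxy ketone by aldol addition and intramolecular displacement of chloride, the chiral ion pair setting the (2R,3S) configuration. This fallback sets out from 17 and returns to the route at 21, making 19 and 20 unnecessary.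

3. Step 12. The ring closure may be diverted to 5-exo attack at the carbon next to the ketone, the epoxide may rearrange before it is opened, or the product may epimerise or ring-contract if the medium turns basic. Fallback: a two-stage closure through a sulfur-stabilised intermediate. Setting out from 21, opening of the oxirane at the benzylic carbon with phenylmethanethiol (BF3·OEt2 cat., CH2Cl2, −78 °C) gives the (2S)-3-(benzylsulfanyl)-2-hydroxy ketone F6 as C3 epimers. Desilylation (Bu4NF, AcOH, THF, 0 °C) gives the corresponding ring A phenol F7. Treatment with AgBF4 (CH2Cl2, 0 °C) ionises the C–S bond, and the benzylic cation stabilised by the ring B oxygens is captured by the phenol under thermodynamic control to give the 2,3-trans product with C3 untouched. This fallback returns to the route at 23.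

**Further compounds**

F1 | step 7 | 3-[(1S,5R,6S)-6-[2-hydroxy-4-(methoxymethoxy)benzoyl]-5-[2,4-bis(methoxymethoxy)phenyl]-3-methylcyclohex-2-en-1-yl]-2,4-bis(methoxymethoxy)benzaldehyde (enantiomer of 16) | CC1=C[C@H](c2c(OCOC)ccc(C=O)c2OCOC)[C@@H](C(=O)c2ccc(OCOC)cc2O)[C@H](c2ccc(OCOC)cc2OCOC)C1
F2 | step 7 | (1S,4R)-camphanate ester of the phenol of 16 | CC1=C[C@@H](c2c(OCOC)ccc(C=O)c2OCOC)[C@H](C(=O)c2ccc(OCOC)cc2OC(=O)[C@@]23CC[C@@](C)(C(=O)O2)C3(C)C)[C@@H](c2ccc(OCOC)cc2OCOC)C1
F3 | step 7 | (1S,4R)-camphanate ester of the phenol of F1 | CC1=C[C@H](c2c(OCOC)ccc(C=O)c2OCOC)[C@@H](C(=O)c2ccc(OCOC)cc2OC(=O)[C@@]23CC[C@@](C)(C(=O)O2)C3(C)C)[C@H](c2ccc(OCOC)cc2OCOC)C1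
F4 | step 11 | 1-[4-(methoxymethoxy)-2-{[tri(propan-2-yl)silyl]oxy}phenyl]ethan-1-one | CC(=O)c1ccc(OCOC)cc1O[Si](C(C)C)(C(C)C)C(C)C
F5 | step 11 | 2-chloro-1-[4-(methoxymethoxy)-2-{[tri(propan-2-yl)silyl]oxy}phenyl]ethan-1-one | ClCC(=O)c1ccc(OCOC)cc1O[Si](C(C)C)(C(C)C)C(C)C
F6 | step 12 | (2S)-3-(benzylsulfanyl)-2-hydroxy-1-[4-(methoxymethoxy)-2-{[tri(propan-2-yl)silyl]oxy}phenyl]propan-1-one carrying at C3 the ring B aryl of 21 (C3 epimers) | CC1=C[C@@H](c2c(OCOC)ccc(C(SCc3ccccc3)[C@@H](O)C(=O)c3ccc(OCOC)cc3O[Si](C(C)C)(C(C)C)C(C)C)c2OCOC)[C@H](C(=O)c2ccc(OCOC)cc2OCOC)[C@@H](c2ccc(OCOC)cc2OCOC)C1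
F7 | step 12 | (2S)-3-(benzylsulfanyl)-2-hydroxy-1-[2-hydroxy-4-(methoxymethoxy)phenyl]propan-1-one carrying at C3 the ring B aryl of 21 (C3 epimers) | CC1=C[C@@H](c2c(OCOC)ccc(C(SCc3ccccc3)[C@@H](O)C(=O)c3ccc(OCOC)cc3O)c2OCOC)[C@H](C(=O)c2ccc(OCOC)cc2OCOC)[C@@H](c2ccc(OCOC)cc2OCOC)C1
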